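## Retrosynthetic overview

1. The oxolane ring is closed last: the C2–O bond forms from a 4-hydroxybenzylic cation and a primary alcohol of an open-chain hexol (sets C2).
2. The C2–C3 bond and the quaternary C3 come from an aldol of an α-silyloxy-β-benzyl-γ-butyrolactone enolate with protected vanillin, anti to the benzyl group.
3. The lactone and its C4 stereocentre come from a prochiral 3-benzyloxetane by enantioselective ring-expansion carbonylation (CO insertion, 4 → 5 ring), the key step.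
4. The oxetane comes from 3-methylideneoxetane and an aryl bromide (hydroboration/Suzuki); both aryl units come from catechol.
5. Ring order: oxetane (bought) → γ-butyrolactone (ring expansion) → opened by LiAlH4 → oxolane.

Assumptions and abbreviations: catechol and 3-methylideneoxetane are purchased. Ar = 3-methoxy-4-[tri(propan-2-yl)silyloxy]phenyl; TIPS = tri(propan-2-yl)silyl; TES = triethylsilyl. Target locants: O1, C2 (aryl), C3 (OH, CH2OH), C4 (benzyl), C5. The sense of induction of the new catalyst in step 4 must be found by experiment; the ligand antipode that gives (4R)-8 is used (written here as R,R).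

## Route

Step 1
Reactants: 1 benzene-1,2-diol (catechol)
Product: 2 2-methoxyphenol
Conditions: MeI (1.0 equiv), K2CO3, acetone, 56 °C; base extraction, distillation
Reagents that add atoms: iodomethane, CI
Why: Williamson ether synthesis on a symmetrical diphenol with one equivalent of MeI gives the mono-ether, which is separated from the neutral diether and from catechol.

Step 2
Reactants: 2 2-methoxyphenol
Product: 4 (4-bromo-2-methoxyphenoxy)tri(propan-2-yl)silane, via 4-bromo-2-methoxyphenol 3 (not isolated)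
Conditions: NBS (1.0 equiv), DMF, 0 °C; then imidazole, TIPSCl, rt
Reagents that add atoms: N-bromosuccinimide, O=C1CCC(=O)N1Br; chlorotri(propan-2-yl)silane, CC(C)[Si](Cl)(C(C)C)C(C)C
Why: Electrophilic aromatic bromination goes para to the free hydroxyl (the stronger donor), and imidazole-mediated O-silylation in the same flask gives an aryl bromide that tolerates bases, organolithiums and hydride.

Step 3
Reactants: 4 (4-bromo-2-methoxyphenoxy)tri(propan-2-yl)silane; 5 3-methylideneoxetane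
Product: 7 3-(ArCH2)oxetane, via 9-(oxetan-3-ylmethyl)-9-borabicyclo[3.3.1]nonane 6 (not isolated)
Conditions: 5, 9-BBN, THF, 0 °C to rt; then 4, Pd(dppf)Cl2 (3 mol%), K3PO4, THF/H2O, 60 °C
Reagents that add atoms: none
Why: Anti-Markovnikov hydroboration puts boron on the exocyclic CH2 and B-alkyl Suzuki–Miyaura coupling forms the aryl–CH2 bond; 7 is achiral with two enantiotopic CH2–O groups.

Step 4
Reactants: 7 3-(ArCH2)oxetane
Product: 8 (4R)-4-(ArCH2)oxolan-2-one
Conditions: [(R,R)-(salen)Cr(THF)2][Co(CO)4] (5 mol%, from (R,R)-(salen)CrCl and NaCo(CO)4; salen = N,N'-bis(3,5-di-tert-butylsalicylidene)cyclohexane-1,2-diamine), CO (60 bar), DME, 60 °C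
Reagents that add atoms: carbon monoxide, [C-]#[O+]
Why: Proposed new method: enantioselective desymmetrising ring-expansion carbonylation of a prochiral 3-monosubstituted oxetane. The chiral Cr(III) cation binds the oxetane oxygen, [Co(CO)4]− opens one of the two enantiotopic CH2–O bonds by SN2 inside the chiral pocket, CO migratory insertion (1,2-alkyl shift from Co to CO) and closure of the metal alkoxide on the acyl-cobalt give the γ-butyrolactone, so the choice of CH2 sets C4 as R. The closest known reactions are the racemic Lewis acid/[Co(CO)4]− ring-expansion carbonylation of oxetanes to γ-butyrolactones, the enantioselective carbonylative desymmetrisation of meso-epoxides with chiral salen-type ion pairs, and chiral (salen)metal desymmetrisations of 3-substituted oxetanes.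

Step 5
Reactants: 8 (4R)-4-(ArCH2)oxolan-2-one
Product: 11 (3R,4S)-4-(ArCH2)-3-(triethylsilyloxy)oxolan-2-one, via potassium lactone enolate 9 (not isolated), via potassium 3-alkoxide 10 (not isolated)
Conditions: KHMDS, THF, −78 °C; 3-phenyl-2-(phenylsulfonyl)oxaziridine, −78 °C; then TESCl, −78 to 0 °C
Reagents that add atoms: 3-phenyl-2-(phenylsulfonyl)oxaziridine, O=S(=O)(c1ccccc1)N1OC1c1ccccc1; chlorotriethylsilane, CC[Si](Cl)(CC)CC
Why: Davis enolate hydroxylation delivers oxygen anti to the C4 benzyl group (trans product; this centre becomes planar again in step 7) and the alkoxide is silylated in situ so that the next enolisation is clean.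

Step 6
Reactants: 4 (4-bromo-2-methoxyphenoxy)tri(propan-2-yl)silane
Product: 13 3-methoxy-4-[tri(propan-2-yl)silyloxy]benzaldehyde, via aryllithium 12 (not isolated)
Conditions: n-BuLi, THF, −78 °C; DMF, −78 to 0 °C; 1 M HCl
Reagents that add atoms: N,N-dimethylformamide, CN(C)C=O
Why: Bromine–lithium exchange followed by formylation with DMF (Bouveault-type) gives the protected vanillin; the aryl silyl ether and methyl ether are inert at −78 °C.

Step 7
Reactants: 11 (3R,4S)-4-(ArCH2)-3-(triethylsilyloxy)oxolan-2-one; 13 3-methoxy-4-[tri(propan-2-yl)silyloxy]benzaldehyde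
Product: 15 (3R,4S)-3-[hydroxy(Ar)methyl]-4-(ArCH2)-3-(triethylsilyloxy)oxolan-2-one (both carbinol epimers), via lithium enolate 14 (not isolated)
Conditions: LDA, THF, −78 °C; 13, −78 °C; AcOH, −78 °C
Reagents that add atoms: none
Why: Lithium enolate aldol addition: 13 adds to the planar α-silyloxy enolate on the face anti to the C4 benzyl group, which sets the quaternary carbon (C3 of the target) with oxygen cis and the new C–C bond trans to the benzyl group; the carbinol centre is left as a mixture because step 9 re-forms it.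

Step 8
Reactants: 15 (3R,4S)-3-[hydroxy(Ar)methyl]-4-(ArCH2)-3-(triethylsilyloxy)oxolan-2-one
Product: 16 (2S,3S)-2-[hydroxy(Ar)methyl]-3-(ArCH2)-2-(triethylsilyloxy)butane-1,4-diol (both carbinol epimers)
Conditions: LiAlH4, THF, 0 °C; Rochelle salt work-up
Reagents that add atoms: none
Why: Hydride reduction of the lactone to the 1,4-diol touches no stereocentre and frees the primary alcohol that will become the ring oxygen.

Step 9
Reactants: 16 (2S,3S)-2-[hydroxy(Ar)methyl]-3-(ArCH2)-2-(triethylsilyloxy)butane-1,4-diol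
Product: 18 (2R,3S,4S)-2-(4-hydroxy-3-methoxyphenyl)-4-[(4-hydroxy-3-methoxyphenyl)methyl]-3-(hydroxymethyl)oxolan-3-ol, via hexol 17 (not isolated)
Conditions: TBAF (3.5 equiv), THF, 0 °C to rt; then aq. HCl to pH 2, rt
Reagents that add atoms: none
Why: Fluoride removes the three silyl groups, and at pH 2 the 4-hydroxybenzylic alcohol ionises (quinone methide/benzylic cation) and is captured by the C4 primary hydroxyl in an SN1 cycloetherification (5-exo-tet); allylic 1,3-strain in the planar cation places the aryl group cis to the tertiary OH and trans to CH2OH, so C2 forms as R while C3 and C4 are untouched.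

## Compound list

1 | benzene-1,2-diol (catechol) | Oc1ccccc1O | starting material
2 | 2-methoxyphenol | COc1ccccc1O | intermediate
3 | 4-bromo-2-methoxyphenol (not isolated) | COc1cc(Br)ccc1O | intermediate
4 | (4-bromo-2-methoxyphenoxy)tri(propan-2-yl)silane | COc1cc(Br)ccc1O[Si](C(C)C)(C(C)C)C(C)C | intermediate
5 | 3-methylideneoxetane | C=C1COC1 | starting material
6 | 9-(oxetan-3-ylmethyl)-9-borabicyclo[3.3.1]nonane (not isolated) | C1OCC1CB1C2CCCC1CCC2 | intermediate
7 | 3-{[3-methoxy-4-(triisopropylsilyloxy)phenyl]methyl}oxetane | COc1cc(CC2COC2)ccc1O[Si](C(C)C)(C(C)C)C(C)C | intermediate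
8 | (4R)-4-{[3-methoxy-4-(triisopropylsilyloxy)phenyl]methyl}oxolan-2-one | COc1cc(C[C@@H]2CC(=O)OC2)ccc1O[Si](C(C)C)(C(C)C)C(C)C | intermediate
9 | potassium (4R)-4-(ArCH2)-4,5-dihydrofuran-2-olate (not isolated) | [K+].[O-]C1=C[C@@H](Cc2ccc(O[Si](C(C)C)(C(C)C)C(C)C)c(OC)c2)CO1 | intermediate
10 | potassium (3R,4S)-4-(ArCH2)-2-oxooxolan-3-olate (not isolated) | [K+].[O-][C@H]1C(=O)OC[C@@H]1Cc1ccc(O[Si](C(C)C)(C(C)C)C(C)C)c(OC)c1 | intermediate
11 | (3R,4S)-4-{[3-methoxy-4-(triisopropylsilyloxy)phenyl]methyl}-3-(triethylsilyloxy)oxolan-2-one | CC[Si](CC)(CC)O[C@H]1C(=O)OC[C@@H]1Cc1ccc(O[Si](C(C)C)(C(C)C)C(C)C)c(OC)c1 | intermediate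
12 | [3-methoxy-4-(triisopropylsilyloxy)phenyl]lithium (not isolated) | [Li]c1ccc(O[Si](C(C)C)(C(C)C)C(C)C)c(OC)c1 | intermediate
13 | 3-methoxy-4-[tri(propan-2-yl)silyloxy]benzaldehyde | COc1cc(C=O)ccc1O[Si](C(C)C)(C(C)C)C(C)C | intermediate
14 | lithium (4S)-4-(ArCH2)-3-(triethylsilyloxy)-4,5-dihydrofuran-2-olate (not isolated) | [Li+].[O-]C1=C(O[Si](CC)(CC)CC)[C@@H](Cc2ccc(O[Si](C(C)C)(C(C)C)C(C)C)c(OC)c2)CO1 | intermediate
15 | (3R,4S)-3-[hydroxy(Ar)methyl]-4-(ArCH2)-3-(triethylsilyloxy)oxolan-2-one, carbinol carbon as both epimers | CC[Si](CC)(CC)O[C@]1(C(O)c2ccc(O[Si](C(C)C)(C(C)C)C(C)C)c(OC)c2)C(=O)OC[C@@H]1Cc1ccc(O[Si](C(C)C)(C(C)C)C(C)C)c(OC)c1 | intermediate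
16 | (2S,3S)-2-[hydroxy(Ar)methyl]-3-(ArCH2)-2-(triethylsilyloxy)butane-1,4-diol, carbinol carbon as both epimers | COc1cc(C(O)[C@@](O[Si](CC)(CC)CC)(CO)[C@H](CO)Cc2ccc(O[Si](C(C)C)(C(C)C)C(C)C)c(OC)c2)ccc1O[Si](C(C)C)(C(C)C)C(C)C | intermediate
17 | (2S,3S)-2-[hydroxy(4-hydroxy-3-methoxyphenyl)methyl]-3-[(4-hydroxy-3-methoxyphenyl)methyl]butane-1,2,4-triol, carbinol carbon as both epimers (not isolated) | COc1cc(C(O)[C@@](O)(CO)[C@H](CO)Cc2ccc(O)c(OC)c2)ccc1O | intermediate
18 | (2R,3S,4S)-2-(4-hydroxy-3-methoxyphenyl)-4-[(4-hydroxy-3-methoxyphenyl)methyl]-3-(hydroxymethyl)oxolan-3-ol | COc1cc(C[C@H]2CO[C@H](c3ccc(O)c(OC)c3)[C@@]2(O)CO)ccc1O | target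

## Step count and risks

Total steps: 9. Longest linear sequence: 8 (steps 1, 2, 3, 4, 5, 7, 8, 9 from catechol); step 6 is a one-step branch from 4.

Steps most likely to fail:

Step 4 (the new reaction). Enantioselectivity is untested and Lewis-acid oligomerisation of the oxetane may compete. The fallback uses known chemistry, sets out from 4 and comes back at 8. Nickel-catalysed reductive cross-electrophile coupling of 4 with 3-(bromomethyl)cyclobutan-1-one (O=C1CC(CBr)C1, seven heavy atoms; NiBr2·glyme, 4,4'-di-tert-butyl-2,2'-bipyridine, Zn, NaI, DMA, 60 °C) gives 3-{[3-methoxy-4-(triisopropylsilyloxy)phenyl]methyl}cyclobutan-1-one F1. A catalytic asymmetric Baeyer–Villiger oxidation of this prochiral ketone (chiral N,N'-dioxide–Sc(OTf)3, m-CPBA, EtOAc, −20 °C) then gives 8, again by ring expansion.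

Step 7 (quaternary centre by a hindered, reversible aldol with an electron-rich aldehyde). The fallback replaces the intermolecular aldol by an intramolecular O-to-C 1,2-acyl shift; it sets out from 8 and 13 and comes back at 17. Hydroxylation of 8 as in step 5 with an aqueous quench gives (3R,4S)-3-hydroxy-4-(ArCH2)oxolan-2-one F2. Oxidation of 13 (NaClO2, NaH2PO4, 2-methylbut-2-ene) gives 3-methoxy-4-(triisopropylsilyloxy)benzoic acid F3. DCC/DMAP coupling gives the α-aroyloxy lactone, (3R,4S)-4-(ArCH2)-2-oxooxolan-3-yl 3-methoxy-4-(triisopropylsilyloxy)benzoate F4. LDA (THF, −78 to −40 °C) moves the aroyl group from oxygen to the enolate carbon on the face anti to the benzyl group and gives (3R,4S)-3-aroyl-3-hydroxy-4-(ArCH2)oxolan-2-one F5. LiAlH4 reduces ketone and lactone to (2S,3S)-2-[hydroxy(Ar)methyl]-3-(ArCH2)butane-1,2,4-triol F6, and TBAF gives 17, which is cyclised as in step 9.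

Step 9 (C2 selectivity under SN1 control; acid can also give an aryltetralin by Friedel–Crafts closure or a pinacol shift). The fallback sets C2 and C3 by reagent control and a stereospecific epoxide opening; it sets out from 8 and 13 and comes back at 18.
- Aldol of the lithium enolate of 8 with 13 gives (3S,4R)-3-[hydroxy(Ar)methyl]-4-(ArCH2)oxolan-2-one F7.
- MsCl/Et3N gives the mesylate, (3S,4R)-3-[(methanesulfonyloxy)(Ar)methyl]-4-(ArCH2)oxolan-2-one F8.
- DBU eliminates it to (3E,4R)-3-(Ar-methylidene)-4-(ArCH2)oxolan-2-one F9.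
- DIBAL-H gives (2E,3R)-2-(Ar-methylidene)-3-(ArCH2)butane-1,4-diol F10.
- Sharpless epoxidation (Ti(OiPr)4, L-(+)-diethyl tartrate, t-BuOOH, 4 Å sieves, CH2Cl2, −20 °C) gives {(2S,3S)-3-Ar-2-[(2S)-1-hydroxy-3-Ar-propan-2-yl]oxiran-2-yl}methanol F11.
- With a trace of CSA the homoallylic-derived primary hydroxyl opens the epoxide at the benzylic carbon (5-endo, inversion) to give the bis-TIPS ether of the target, (2R,3S,4S)-2-Ar-4-(ArCH2)-3-(hydroxymethyl)oxolan-3-ol F12.
- TBAF gives 18.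

## Further compounds

F1 | step 4 | 3-{[3-methoxy-4-(triisopropylsilyloxy)phenyl]methyl}cyclobutan-1-one | COc1cc(CC2CC(=O)C2)ccc1O[Si](C(C)C)(C(C)C)C(C)C
F2 | step 7 | (3R,4S)-3-hydroxy-4-{[3-methoxy-4-(triisopropylsilyloxy)phenyl]methyl}oxolan-2-one | O[C@H]1C(=O)OC[C@@H]1Cc1ccc(O[Si](C(C)C)(C(C)C)C(C)C)c(OC)c1
F3 | step 7 | 3-methoxy-4-(triisopropylsilyloxy)benzoic acid | COc1cc(C(=O)O)ccc1O[Si](C(C)C)(C(C)C)C(C)C
F4 | step 7 | (3R,4S)-4-(ArCH2)-2-oxooxolan-3-yl 3-methoxy-4-(triisopropylsilyloxy)benzoate | COc1cc(C(=O)O[C@H]2C(=O)OC[C@@H]2Cc3ccc(O[Si](C(C)C)(C(C)C)C(C)C)c(OC)c3)ccc1O[Si](C(C)C)(C(C)C)C(C)C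
F5 | step 7 | (3R,4S)-3-hydroxy-3-[3-methoxy-4-(triisopropylsilyloxy)benzoyl]-4-(ArCH2)oxolan-2-one | COc1cc(C(=O)[C@@]2(O)C(=O)OC[C@@H]2Cc3ccc(O[Si](C(C)C)(C(C)C)C(C)C)c(OC)c3)ccc1O[Si](C(C)C)(C(C)C)C(C)C
F6 | step 7 | (2S,3S)-2-[hydroxy(Ar)methyl]-3-(ArCH2)butane-1,2,4-triol, carbinol carbon as both epimers | COc1cc(C(O)[C@@](O)(CO)[C@H](CO)Cc2ccc(O[Si](C(C)C)(C(C)C)C(C)C)c(OC)c2)ccc1O[Si](C(C)C)(C(C)C)C(C)C
F7 | step 9 | (3S,4R)-3-[hydroxy(Ar)methyl]-4-(ArCH2)oxolan-2-one, carbinol carbon as both epimers | COc1cc(C(O)[C@H]2C(=O)OC[C@@H]2Cc3ccc(O[Si](C(C)C)(C(C)C)C(C)C)c(OC)c3)ccc1O[Si](C(C)C)(C(C)C)C(C)C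
F8 | step 9 | (3S,4R)-3-[(methanesulfonyloxy)(Ar)methyl]-4-(ArCH2)oxolan-2-one | COc1cc(C(OS(C)(=O)=O)[C@H]2C(=O)OC[C@@H]2Cc3ccc(O[Si](C(C)C)(C(C)C)C(C)C)c(OC)c3)ccc1O[Si](C(C)C)(C(C)C)C(C)C
F9 | step 9 | (3E,4R)-3-(Ar-methylidene)-4-(ArCH2)oxolan-2-one | COc1cc(/C=C2/C(=O)OC[C@@H]2Cc3ccc(O[Si](C(C)C)(C(C)C)C(C)C)c(OC)c3)ccc1O[Si](C(C)C)(C(C)C)C(C)C
F10 | step 9 | (2E,3R)-2-(Ar-methylidene)-3-(ArCH2)butane-1,4-diol | COc1cc(/C=C(/CO)[C@H](CO)Cc2ccc(O[Si](C(C)C)(C(C)C)C(C)C)c(OC)c2)ccc1O[Si](C(C)C)(C(C)C)C(C)C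
F11 | step 9 | {(2S,3S)-3-Ar-2-[(2S)-1-hydroxy-3-Ar-propan-2-yl]oxiran-2-yl}methanol | COc1cc([C@@H]2O[C@]2(CO)[C@H](CO)Cc3ccc(O[Si](C(C)C)(C(C)C)C(C)C)c(OC)c3)ccc1O[Si](C(C)C)(C(C)C)C(C)C
F12 | step 9 | (2R,3S,4S)-2-Ar-4-(ArCH2)-3-(hydroxymethyl)oxolan-3-ol (bis-TIPS ether of the target) | COc1cc(C[C@H]2CO[C@H](c3ccc(O[Si](C(C)C)(C(C)C)C(C)C)c(OC)c3)[C@@]2(O)CO)ccc1O[Si](C(C)C)(C(C)C)C(C)C
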